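All constants are invented, and the outcome is calculated.

A referee wants four numbers from the flask, and one ratio supplies them.

first end groups 0.010 M; second end groups 1.00 equiv; time 50 min

    first end groups + second end groups → links + by-product (k1 = 3.3 L mol⁻¹ s⁻¹)
    second end groups + links → over-reaction product (k2 = 1.2 L mol⁻¹ s⁻¹)
    links ⇌ isomer of the product (K3 = 0.55, k3 = 0.0083 s⁻¹)

1. which holds at 50 min: what has brought the reaction to rest, or that it has not come to rest (forward and back rates have come level / all of the first end groups has reacted / the second end groups has run out first / it is still moving)
2. conversion of first end groups at 50 min
3. amount of links at 50 min, in percent of the first end groups charged
4. amount of isomer of the product at 50 min, in percent of the first end groups charged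

- the reaction counts as stopped when no species that holds the first end groups changes by six tenths of a point or more over the second half of the time
- run time (flask): 50 min

Let a be the fraction of first end groups left, and p the fraction standing as the pair, links plus isomer of the product. The ledger counts second end groups, the limiting reagent. Each first end group reacted takes one. Each over-reaction product takes one more, and that product is the reacted fraction minus p. With e equivalents charged, the books close at a = 1 − (e + p)/2.

The pair loses links by over-reaction. Per first end group lost, that loss is s·p/a, where s, the sheltered selectivity factor, is the over-reaction constant over the link-forming constant, divided by one plus K3: 0.235. Integrated in the fraction left, this gives p = (a^s − a)/(1 − s).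

Two rounds of the closing leave a = 18.1%. But s assumes a balanced pair, and the pair's relaxation half-life is 0.494 min, while first end groups, with the other concentrations as charged, have a half-life of 0.35 min. Unsheltered, the ratio is 0.364, and a = 22.1%.

My reckoning takes the midpoint, 20.1% left. That is conversion 79.9%, and p = 1 − 2a splits by K3, since relaxation is short against 50 min: links 38.5%, isomer 21.2%.

The forecast gives the second end groups has run out first, with 81%, 40% and 22%, reasoning that “over-reaction also consumes the second end groups”.

The flask gives the second end groups has run out first, with 0% of them left, conversion 80.3%, links 39.1% and isomer 21.5%. A neighbour flask, like this one but for its second end groups, is charged with e = 0.400. The same closing, in two rounds from a = 1 − e, leaves 61.8% with s and 62.6% unsheltered. The midpoint means conversion 37.8% and over-reaction product 2.20%. That neighbour flask gives conversion 37.3% and over-reaction product 2.69%.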